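**Plan**

1. Retrosynthesis (abietane numbering; C20 is the bridge methylene): the O-benzyl and O-acetyl bonds are cut first, then C10–C20, O7–C20, C7–C8, C9–C10 and C5–C6.
2. Enabling feature: C20 is a CH2 held between O7 and the quaternary C10, and C10 is β to C2 through C1. With C2 as a ketone and C1=C10 as an alkene, an O7–CH2 radical can close the six-membered bridge ring O7–C20–C10–C9–C8–C7 by conjugate addition.
3. Forward order: ring A (dimedone enol ether, alkylated at the future C5) is joined to ring C (3-isopropylcatechol as a 6-metallated dibenzyl ether) at C9–C10. Ring B closes by Friedel–Crafts acylation at C8, the oxygen bridge closes in the radical step, then C2 is adjusted and the catechol freed.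
4. Stereochemistry: C5 is formed racemic. C7 is set relative to C5 by axial hydride delivery, and the (5S,7S) series is selected by lipase resolution. C10 (R) is dictated by the C7 tether, and C2 (S) comes from a thermodynamically controlled ketyl reduction.
5. Assumption: 3-isopropylcatechol, 3-ethoxy-5,5-dimethylcyclohex-2-enone, tert-butyl bromoacetate and ethyl diazoacetate are purchased. The catechol is carried as its dibenzyl ether because these ethers tolerate the acid of the acylation and leave by neutral hydrogenolysis.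

Key step: step 13

**Route**

Step 1
Reactants: 1 3-isopropylcatechol
Product: 2 1,2-bis(methoxymethoxy)-3-isopropylbenzene
Conditions: MOMCl, iPr2NEt, CH2Cl2, 0 °C → rt
Reagents that add atoms: chloromethyl methyl ether (COCCl)
Why: Base-mediated O-alkylation (MOM ether formation) of both phenols installs the acetal groups that direct the lithiation of step 2.

Step 2
Reactants: 2 1,2-bis(methoxymethoxy)-3-isopropylbenzene
Product: 4 1-bromo-2,3-bis(methoxymethoxy)-4-isopropylbenzene, via aryllithium 3 (not isolated)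
Conditions: n-BuLi, TMEDA, THF, 0 °C; then BrCH2CH2Br, −78 °C → rt
Reagents that add atoms: 1,2-dibromoethane (BrCCBr)
Why: Directed ortho-metalation: the only ring position ortho to a MOM ether is C6 (the other neighbour of the diether carries the isopropyl group), and the aryllithium is trapped by bromine transfer from 1,2-dibromoethane.

Step 3
Reactants: 4 1-bromo-2,3-bis(methoxymethoxy)-4-isopropylbenzene
Product: 5 3-bromo-6-isopropylbenzene-1,2-diol
Conditions: HCl (cat.), MeOH, 50 °C
Reagents that add atoms: none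
Why: Acid-catalysed methanolysis of the aryl MOM acetals frees the catechol so that it can be re-protected with groups that survive the acid of step 7 and leave by hydrogenolysis.

Step 4
Reactants: 5 3-bromo-6-isopropylbenzene-1,2-diol
Product: 6 1-bromo-2,3-bis(benzyloxy)-4-isopropylbenzene
Conditions: BnBr, K2CO3, DMF, 60 °C
Reagents that add atoms: benzyl bromide (BrCc1ccccc1)
Why: Williamson etherification of both phenoxides.

Step 5
Reactants: 7 3-ethoxy-5,5-dimethylcyclohex-2-en-1-one; 8 tert-butyl bromoacetate
Product: 10 racemic tert-butyl 2-(4-ethoxy-6,6-dimethyl-2-oxocyclohex-3-en-1-yl)acetate, via lithium dienolate 9 (not isolated)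
Conditions: LiN(iPr)2, THF, −78 °C; then 8, DMPU, −78 → −20 °C
Reagents that add atoms: none
Why: Stork–Danheiser-type kinetic α′-enolate alkylation: LiN(iPr)2 deprotonates the vinylogous ester only at C6, and the reactive α-bromo ester alkylates this carbon, which becomes C5 (racemic).

Step 6
Reactants: 6 1-bromo-2,3-bis(benzyloxy)-4-isopropylbenzene; 10 racemic tert-butyl 2-(4-ethoxy-6,6-dimethyl-2-oxocyclohex-3-en-1-yl)acetate
Product: 14 racemic tert-butyl 2-[2-(2,3-bis(benzyloxy)-4-isopropylphenyl)-6,6-dimethyl-4-oxocyclohex-2-en-1-yl]acetate, via aryllithium 11 (not isolated), via arylcerium dichloride 12 (not isolated), via tertiary carbinol 13 (not isolated)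
Conditions: 6, n-BuLi, THF, −78 °C; CeCl3 (anhydrous), −78 °C; then 10, −78 → 0 °C; then 2 M HCl, THF, rt
Reagents that add atoms: water (O)
Why: Stork–Danheiser sequence: the weakly basic arylcerium reagent adds 1,2 to the hindered, enolisable vinylogous-ester carbonyl without touching the tert-butyl ester, and aqueous acid converts the carbinol into the transposed 3-aryl enone (C1=C10, C2=O).

Step 7
Reactants: 14 racemic tert-butyl 2-[2-(2,3-bis(benzyloxy)-4-isopropylphenyl)-6,6-dimethyl-4-oxocyclohex-2-en-1-yl]acetate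
Product: 17 racemic 11,12-bis(benzyloxy)-20-norabieta-1(10),8,11,13-tetraene-2,7-dione, via carboxylic acid 15 (not isolated), via mixed anhydride 16 (not isolated)
Conditions: TFA, CH2Cl2, 0 °C → rt; evaporate; then TFAA, CH2Cl2, 0 °C
Reagents that add atoms: none
Why: Intramolecular Friedel–Crafts acylation: TFA removes the tert-butyl group, TFAA activates the acid as its mixed anhydride, and C8 (para to the C12 benzyloxy group), the only position that can close ring B, is acylated; the dione is worked up cold and used at once because it is a tautomer of a naphthol.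

Step 8
Reactants: 17 racemic 11,12-bis(benzyloxy)-20-norabieta-1(10),8,11,13-tetraene-2,7-dione
Product: 18 racemic (5S*,7S*)-11,12-bis(benzyloxy)-20-norabieta-1(10),8,11,13-tetraene-2,7-diol (both C2 epimers)
Conditions: NaBH4, CeCl3·7H2O, MeOH/CH2Cl2, −78 → −30 °C
Reagents that add atoms: none
Why: Luche reduction of both carbonyls, chosen because neither ketone can be reduced selectively with confidence; hydride should add to C7 along the axial trajectory on the face of the pseudoaxial H-5, placing the 7-hydroxyl pseudoequatorial and cis to C4, while the configuration at C2 is irrelevant.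

Step 9
Reactants: 18 racemic (5S*,7S*)-11,12-bis(benzyloxy)-20-norabieta-1(10),8,11,13-tetraene-2,7-diol
Product: 19 racemic (5S*,7S*)-11,12-bis(benzyloxy)-7-hydroxy-20-norabieta-1(10),8,11,13-tetraen-2-one
Conditions: activated MnO2, CH2Cl2, rt, monitored
Reagents that add atoms: none
Why: Allylic oxidation with MnO2: the C2 carbinol is allylic and conjugated to the arene and should be oxidised faster than the benzylic C7 carbinol, and any dione 17 from over-oxidation is returned to step 8.

Step 10
Reactants: 19 racemic (5S*,7S*)-11,12-bis(benzyloxy)-7-hydroxy-20-norabieta-1(10),8,11,13-tetraen-2-one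
Product: 20 (5S,7S)-11,12-bis(benzyloxy)-7-hydroxy-20-norabieta-1(10),8,11,13-tetraen-2-one
Conditions: Burkholderia cepacia lipase (Amano PS, immobilised), vinyl acetate, MTBE, 35 °C, stopped slightly past half conversion
Reagents that add atoms: none
Why: Lipase-catalysed kinetic resolution by irreversible acyl transfer: by Kazlauskas' rule (arene as the large, C6 methylene as the medium substituent) the (7R)-enantiomer should be acetylated, leaving the (5S,7S)-alcohol, which is separated from the acetate by chromatography.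

Step 11
Reactants: 20 (5S,7S)-11,12-bis(benzyloxy)-7-hydroxy-20-norabieta-1(10),8,11,13-tetraen-2-one; 21 ethyl diazoacetate
Product: 22 ethyl 2-{[(5S,7S)-11,12-bis(benzyloxy)-2-oxo-20-norabieta-1(10),8,11,13-tetraen-7-yl]oxy}acetate
Conditions: Rh2(OAc)4 (2 mol%), CH2Cl2, rt, slow addition of 21
Reagents that add atoms: none
Why: Rhodium-carbenoid O–H insertion etherifies the secondary alcohol under neutral conditions, avoiding alkoxide bases that would deprotonate the γ-position (C5) of the enone.

Step 12
Reactants: 22 ethyl 2-{[(5S,7S)-11,12-bis(benzyloxy)-2-oxo-20-norabieta-1(10),8,11,13-tetraen-7-yl]oxy}acetate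
Product: 23 2-{[(5S,7S)-11,12-bis(benzyloxy)-2-oxo-20-norabieta-1(10),8,11,13-tetraen-7-yl]oxy}acetic acid
Conditions: LiOH, THF/H2O, 0 °C; then cold 1 M HCl to pH 3
Reagents that add atoms: lithium hydroxide ([Li+].[OH-])
Why: Saponification of the activated α-alkoxy ester, run cold and briefly so that the base does not enolise the enone towards C5.

Step 13
Reactants: 23 2-{[(5S,7S)-11,12-bis(benzyloxy)-2-oxo-20-norabieta-1(10),8,11,13-tetraen-7-yl]oxy}acetic acid
Product: 24 (5S,7S,10R)-11,12-bis(benzyloxy)-7,20-epoxyabieta-8,11,13-trien-2-one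
Conditions: [Ir(dF(CF3)ppy)2(dtbbpy)]PF6 (2 mol%), K2HPO4, DMF (0.01 M), 450 nm LEDs, rt, degassed
Reagents that add atoms: none
Why: The carboxylate of 23 is oxidised by the photoexcited iridium complex and loses CO2; the nucleophilic O7–CH2 radical (C20) adds to C10, the β-carbon of the C1=C10–C2=O enone, and the resulting C1 α-keto radical is reduced by the reduced photocatalyst and protonated. The closest known reaction type is the photoredox decarboxylative Giese addition of α-alkoxy carboxylic acids to enones, used here intramolecularly. The ring that closes is the six-membered O7–C20–C10–C9–C8–C7 ring (the oxygen bridge of a 2-oxabicyclo[2.2.2]octene), formed 6-exo-trig. The new quaternary centre C10 is controlled by the tether: the radical can reach C10 only on the face that carries the C7 oxygen, which is the face anti to H-5, so C10 (R) follows from C7 and C5. The step needs exo attack at C10 rather than endo attack at C1 and no loss of the radical by hydrogen transfer: the polarity match and the smaller ring favour C10, the only weak C–H bond within reach (C5–H) lies on the opposite face, and in the boat conformer of ring B the C7 oxygen is pseudoaxial and holds C20 directly over C10. High dilution suppresses intermolecular addition.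

Step 14
Reactants: 24 (5S,7S,10R)-11,12-bis(benzyloxy)-7,20-epoxyabieta-8,11,13-trien-2-one
Product: 25 (2S,5S,7S,10R)-11,12-bis(benzyloxy)-7,20-epoxyabieta-8,11,13-trien-2-ol
Conditions: SmI2 (2.5 equiv), H2O, Et3N, THF, 0 °C, short reaction time
Reagents that add atoms: none
Why: Ketyl-type (dissolving-metal-like) reduction with SmI2/water/amine: protonation of the C2 carbanion should leave oxygen in the equatorial 2α position, away from the syn-axial C20 methylene and 4β-methyl group, whereas hydride reagents would attack the open α-face and give the axial alcohol.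

Step 15
Reactants: 25 (2S,5S,7S,10R)-11,12-bis(benzyloxy)-7,20-epoxyabieta-8,11,13-trien-2-ol
Product: 26 (2S,5S,7S,10R)-11,12-bis(benzyloxy)-7,20-epoxyabieta-8,11,13-trien-2-yl acetate
Conditions: Ac2O, pyridine, DMAP (cat.), CH2Cl2, rt
Reagents that add atoms: acetic anhydride (CC(=O)OC(C)=O)
Why: DMAP-catalysed acylation of the unhindered equatorial alcohol.

Step 16
Reactants: 26 (2S,5S,7S,10R)-11,12-bis(benzyloxy)-7,20-epoxyabieta-8,11,13-trien-2-yl acetate
Product: 27 (2S,5S,7S,10R)-7,20-epoxy-11,12-dihydroxyabieta-8,11,13-trien-2-yl acetate (CNP0485560.1)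
Conditions: H2 (1 atm), 10% Pd/C, EtOAc, rt, under argon on work-up
Reagents that add atoms: none
Why: Catalytic hydrogenolysis of the two aryl benzyl ethers; the bridging C7–O bond is also benzylic but belongs to a hindered bicyclic ether on a fully substituted arene and should survive if the reaction is stopped after uptake of two equivalents of hydrogen.

**Compound list**

1 | 3-isopropylcatechol | CC(C)c1cccc(O)c1O | starting material
2 | 1,2-bis(methoxymethoxy)-3-isopropylbenzene | CC(C)c1cccc(OCOC)c1OCOC | intermediate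
3 | [2,3-bis(methoxymethoxy)-4-isopropylphenyl]lithium | [Li]c1ccc(C(C)C)c(OCOC)c1OCOC | intermediate (not isolated)
4 | 1-bromo-2,3-bis(methoxymethoxy)-4-isopropylbenzene | Brc1ccc(C(C)C)c(OCOC)c1OCOC | intermediate
5 | 3-bromo-6-isopropylbenzene-1,2-diol | Brc1ccc(C(C)C)c(O)c1O | intermediate
6 | 1-bromo-2,3-bis(benzyloxy)-4-isopropylbenzene | Brc1ccc(C(C)C)c(OCc2ccccc2)c1OCc1ccccc1 | intermediate
7 | 3-ethoxy-5,5-dimethylcyclohex-2-en-1-one (dimedone ethyl enol ether) | CCOC1=CC(=O)CC(C)(C)C1 | starting material
8 | tert-butyl bromoacetate | CC(C)(C)OC(=O)CBr | starting material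
9 | kinetic lithium dienolate of 7 (lithium 4-ethoxy-6,6-dimethylcyclohexa-1,3-dien-2-olate) | CCOC1=CC(O[Li])=CC(C)(C)C1 | intermediate (not isolated)
10 | racemic tert-butyl 2-(4-ethoxy-6,6-dimethyl-2-oxocyclohex-3-en-1-yl)acetate | CCOC1=CC(=O)C(CC(=O)OC(C)(C)C)C(C)(C)C1 | intermediate
11 | [2,3-bis(benzyloxy)-4-isopropylphenyl]lithium | [Li]c1ccc(C(C)C)c(OCc2ccccc2)c1OCc1ccccc1 | intermediate (not isolated)
12 | [2,3-bis(benzyloxy)-4-isopropylphenyl]cerium dichloride | Cl[Ce](Cl)c1ccc(C(C)C)c(OCc2ccccc2)c1OCc1ccccc1 | intermediate (not isolated)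
13 | racemic tert-butyl 2-[2-(2,3-bis(benzyloxy)-4-isopropylphenyl)-4-ethoxy-2-hydroxy-6,6-dimethylcyclohex-3-en-1-yl]acetate | CCOC1=CC(O)(c2ccc(C(C)C)c(OCc3ccccc3)c2OCc2ccccc2)C(CC(=O)OC(C)(C)C)C(C)(C)C1 | intermediate (not isolated)
14 | racemic tert-butyl 2-[2-(2,3-bis(benzyloxy)-4-isopropylphenyl)-6,6-dimethyl-4-oxocyclohex-2-en-1-yl]acetate | O=C1C=C(c2ccc(C(C)C)c(OCc3ccccc3)c2OCc2ccccc2)C(CC(=O)OC(C)(C)C)C(C)(C)C1 | intermediate
15 | racemic 2-[2-(2,3-bis(benzyloxy)-4-isopropylphenyl)-6,6-dimethyl-4-oxocyclohex-2-en-1-yl]acetic acid | O=C1C=C(c2ccc(C(C)C)c(OCc3ccccc3)c2OCc2ccccc2)C(CC(=O)O)C(C)(C)C1 | intermediate (not isolated)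
16 | mixed anhydride of 15 with trifluoroacetic acid | O=C1C=C(c2ccc(C(C)C)c(OCc3ccccc3)c2OCc2ccccc2)C(CC(=O)OC(=O)C(F)(F)F)C(C)(C)C1 | intermediate (not isolated)
17 | racemic 11,12-bis(benzyloxy)-20-norabieta-1(10),8,11,13-tetraene-2,7-dione | O=C1C=C2c3c(OCc4ccccc4)c(OCc4ccccc4)c(C(C)C)cc3C(=O)CC2C(C)(C)C1 | intermediate
18 | racemic (5S*,7S*)-11,12-bis(benzyloxy)-20-norabieta-1(10),8,11,13-tetraene-2,7-diol, C2 epimers (one enantiomer drawn) | OC1C=C2c3c(OCc4ccccc4)c(OCc4ccccc4)c(C(C)C)cc3[C@@H](O)C[C@H]2C(C)(C)C1 | intermediate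
19 | racemic (5S*,7S*)-11,12-bis(benzyloxy)-7-hydroxy-20-norabieta-1(10),8,11,13-tetraen-2-one (one enantiomer drawn) | O=C1C=C2c3c(OCc4ccccc4)c(OCc4ccccc4)c(C(C)C)cc3[C@@H](O)C[C@H]2C(C)(C)C1 | intermediate
20 | (5S,7S)-11,12-bis(benzyloxy)-7-hydroxy-20-norabieta-1(10),8,11,13-tetraen-2-one (single enantiomer) | O=C1C=C2c3c(OCc4ccccc4)c(OCc4ccccc4)c(C(C)C)cc3[C@@H](O)C[C@H]2C(C)(C)C1 | intermediate
21 | ethyl diazoacetate | CCOC(=O)C=[N+]=[N-] | starting material
22 | ethyl 2-{[(5S,7S)-11,12-bis(benzyloxy)-2-oxo-20-norabieta-1(10),8,11,13-tetraen-7-yl]oxy}acetate | O=C1C=C2c3c(OCc4ccccc4)c(OCc4ccccc4)c(C(C)C)cc3[C@@H](OCC(=O)OCC)C[C@H]2C(C)(C)C1 | intermediate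
23 | 2-{[(5S,7S)-11,12-bis(benzyloxy)-2-oxo-20-norabieta-1(10),8,11,13-tetraen-7-yl]oxy}acetic acid | O=C1C=C2c3c(OCc4ccccc4)c(OCc4ccccc4)c(C(C)C)cc3[C@@H](OCC(=O)O)C[C@H]2C(C)(C)C1 | intermediate
24 | (5S,7S,10R)-11,12-bis(benzyloxy)-7,20-epoxyabieta-8,11,13-trien-2-one | O=C1CC(C)(C)[C@@H]2C[C@@H]3OC[C@@]2(C1)c1c3cc(C(C)C)c(OCc2ccccc2)c1OCc1ccccc1 | intermediate
25 | (2S,5S,7S,10R)-11,12-bis(benzyloxy)-7,20-epoxyabieta-8,11,13-trien-2-ol (2α, equatorial) | O[C@H]1CC(C)(C)[C@@H]2C[C@@H]3OC[C@@]2(C1)c1c3cc(C(C)C)c(OCc2ccccc2)c1OCc1ccccc1 | intermediate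
26 | (2S,5S,7S,10R)-11,12-bis(benzyloxy)-7,20-epoxyabieta-8,11,13-trien-2-yl acetate | CC(=O)O[C@H]1CC(C)(C)[C@@H]2C[C@@H]3OC[C@@]2(C1)c1c3cc(C(C)C)c(OCc2ccccc2)c1OCc1ccccc1 | intermediate
27 | (2S,5S,7S,10R)-7,20-epoxy-11,12-dihydroxyabieta-8,11,13-trien-2-yl acetate | CC(=O)O[C@H]1CC(C)(C)[C@@H]2C[C@@H]3OC[C@@]2(C1)c1c3cc(C(C)C)c(O)c1O | target

**Step count and risks**

Total steps: 16. Longest linear sequence: 15 steps (steps 1–4 and 6–16, from 3-isopropylcatechol).

Steps most likely to fail:

1. Step 13 (radical ring closure). The electron-rich bis(benzyloxy)arene may quench the strongly oxidising excited photocatalyst. The α-alkoxymethyl radical may also be oxidised to an oxocarbenium ion before it reaches C10 through the boat conformer of ring B, giving decarboxylated but uncyclised material. Fallback, setting out from acid 23: condensation with N-hydroxyphthalimide (N,N'-diisopropylcarbodiimide, cat. DMAP, CH2Cl2) would give the N-acyloxyphthalimide F1. Irradiation of F1 with Ru(bpy)3(PF6)2, Hantzsch ester and iPr2NEt in CH2Cl2 (blue light) generates the same C20 radical by reductive fragmentation in a medium free of oxidants. The C1 radical is then quenched by hydrogen transfer from the Hantzsch ester, and the sequence returns to the route at ketone 24.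

2. Step 10 (resolution). Acyl transfer may be slow or poorly enantioselective because the hindered tricyclic carbinol does not fit the binding pockets of the lipase. Fallback, setting out from racemic alcohol 19: Steglich esterification with (R)-O-methylmandelic acid (DCC, DMAP, CH2Cl2, 0 °C) would give two diastereomeric esters. These are the ester of the (5S,7S)-alcohol F2 and the ester of the (5R,7R)-alcohol F3, to be separated by chromatography or crystallisation. Mild methanolysis of F2 (K2CO3, MeOH, 0 °C) returns to the route at alcohol 20.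

3. Step 14 (C2 reduction). Protonation of the C2 ketyl/carbanion from the open α-face would give the axial 2β-alcohol (poor facial selectivity), and prolonged exposure to the reductant may cleave benzyl ethers. Fallback, setting out from ketone 24: NaBH4 (MeOH, 0 °C) delivers hydride from the α-face to give the axial (2R)-alcohol F4. Oppenauer/Meerwein–Ponndorf–Verley equilibration of F4 (Al(OiPr)3, catalytic acetone, iPrOH/toluene, reflux) then drains it into the thermodynamically favoured equatorial alcohol, returning to the route at 25.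

**Further compounds**

F1 | step 13 | 1,3-dioxoisoindolin-2-yl 2-{[(5S,7S)-11,12-bis(benzyloxy)-2-oxo-20-norabieta-1(10),8,11,13-tetraen-7-yl]oxy}acetate | O=C1C=C2c3c(OCc4ccccc4)c(OCc4ccccc4)c(C(C)C)cc3[C@@H](OCC(=O)ON3C(=O)c4ccccc4C3=O)C[C@H]2C(C)(C)C1
F2 | step 10 | (5S,7S)-11,12-bis(benzyloxy)-2-oxo-20-norabieta-1(10),8,11,13-tetraen-7-yl (R)-2-methoxy-2-phenylacetate | O=C1C=C2c3c(OCc4ccccc4)c(OCc4ccccc4)c(C(C)C)cc3[C@@H](OC(=O)[C@H](OC)c3ccccc3)C[C@H]2C(C)(C)C1
F3 | step 10 | (5R,7R)-11,12-bis(benzyloxy)-2-oxo-20-norabieta-1(10),8,11,13-tetraen-7-yl (R)-2-methoxy-2-phenylacetate | O=C1C=C2c3c(OCc4ccccc4)c(OCc4ccccc4)c(C(C)C)cc3[C@H](OC(=O)[C@H](OC)c3ccccc3)C[C@@H]2C(C)(C)C1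
F4 | step 14 | (2R,5S,7S,10R)-11,12-bis(benzyloxy)-7,20-epoxyabieta-8,11,13-trien-2-ol (2β, axial) | O[C@@H]1CC(C)(C)[C@@H]2C[C@@H]3OC[C@@]2(C1)c1c3cc(C(C)C)c(OCc2ccccc2)c1OCc1ccccc1
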